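**Strategy.** The route rests on cutting the dioxane ring at C3, the carbon that carries O4 (the ether to C4a of ring A), the methyl group and the bond to the benzylic carbon C2. C3 is treated as a former carbene carbon: in one operation a rhodium carbenoid from ethyl diazoacetate is joined to a phenol oxygen (O4–C3) and to the formyl carbon of 3,4,5-trimethoxybenzaldehyde (C2–C3), setting both stereocentres as the threo pair. The precursors are the diazo ester, the aldehyde and a 5-bromovanillin-derived phenol whose formyl group is masked as a dioxolane and whose ortho bromide later closes O1–C8a. The ester carbon becomes the C3 methyl group.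

Key step: step 2

Remark: all bicyclic compounds are numbered as O1, C2 (aryl), C3 (methyl), O4, C4a, C5 (OMe), C6, C7 (side chain), C8, C8a; ring A is the benzo ring.
Remark: the sense of induction of the chiral acid cannot be predicted with certainty; the (R)-acid is written and its antipode is used if a screen shows the opposite sense.
Remark: the aryloxy-bearing carbon is S in ester 6 and R in 7–9 only because CIP priorities change on reduction of the ester; its spatial arrangement is never touched.

Step 1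
Reactants: 1 5-bromovanillin
Product: 2 2-bromo-4-(1,3-dioxolan-2-yl)-6-methoxyphenol
Conditions: ethylene glycol (4 equiv), TsOH·H2O (cat.), toluene, reflux, Dean–Stark; Et3N quench
Reagents that add atoms: ethylene glycol, OCCO
Why: Acid-catalysed acetalisation with azeotropic removal of water drives the equilibrium to the cyclic acetal without touching the phenol; the mask removes the only competing electrophile of step 2 and shields the formyl group from the hydrides of steps 3 and 5.

Step 2
Reactants: 2 2-bromo-4-(1,3-dioxolan-2-yl)-6-methoxyphenol; 3 ethyl diazoacetate; 4 3,4,5-trimethoxybenzaldehyde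
Product: 6 ethyl (2S,3R)-2-[2-bromo-4-(1,3-dioxolan-2-yl)-6-methoxyphenoxy]-3-hydroxy-3-(3,4,5-trimethoxyphenyl)propanoate, via oxonium ylide 5 (not isolated)
Conditions: Rh2(OAc)4 (2 mol%), (R)-3,3'-bis(2,4,6-triisopropylphenyl)-1,1'-binaphthyl-2,2'-diyl hydrogen phosphate (10 mol%), 4 (2 equiv), 4 Å MS, CH2Cl2, −20 °C, 3 (1.5 equiv) added slowly by syringe pump
Reagents that add atoms: none
Why: Proposed new method: Rh2(OAc)4 turns 3 into an electrophilic carbenoid, the phenol oxygen of 2 adds to it to give the protic oxonium ylide 5, an enol equivalent, and 5 adds through carbon to the formyl group of 4, which is held and activated by hydrogen bonding to the chiral phosphoric acid, before the 1,2-proton shift can deliver the plain O–H insertion product; the closest known reaction type is the rhodium/Brønsted-acid co-catalysed three-component aldol-type trapping of alcohol-derived oxonium ylides (from aryl diazoacetates) by activated aldehydes or imines, which has not been shown for a phenol combined with an acceptor-only diazo ester and an electron-rich benzaldehyde. Two bonds, O4–C3 and C2–C3, are made at the former carbene carbon and no ring is closed. Both stereocentres arise in the C–C bond-forming event: the phosphoric acid is expected to bind the O–H of the ylide with its P=O oxygen and the aldehyde with its P–OH group, and the 3,3'-aryl groups of this cyclic, bifunctional transition state decide which faces of the enol (C3) and of the aldehyde (C2) meet, the compact arrangement placing the two oxygens syn, i.e. threo. The step needs chemoselectivity (aldol trapping faster than proton shift), threo selectivity and enantioselectivity; the substrates help because 2 offers a single O–H and no free carbonyl group, 4 is the only electrophile and cannot enolise, and the excess of 4, the slow addition of 3 and the low temperature keep the short-lived ylide surrounded by activated aldehyde, while the sieves keep the acetal from hydrolysing.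

Step 3
Reactants: 6 ethyl (2S,3R)-2-[2-bromo-4-(1,3-dioxolan-2-yl)-6-methoxyphenoxy]-3-hydroxy-3-(3,4,5-trimethoxyphenyl)propanoate
Product: 7 (1R,2R)-2-[2-bromo-4-(1,3-dioxolan-2-yl)-6-methoxyphenoxy]-1-(3,4,5-trimethoxyphenyl)propane-1,3-diol
Conditions: LiBH4, THF, 0 °C to rt; aq. NH4Cl
Reagents that add atoms: none
Why: Chemoselective borohydride reduction of the lithium-chelated α-aryloxy β-hydroxy ester leaves aryl bromide, acetal and both stereocentres untouched, and doing it first removes the epimerisable α-hydrogen and the retro-aldol pathway before any basic step.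

Step 4
Reactants: 7 (1R,2R)-2-[2-bromo-4-(1,3-dioxolan-2-yl)-6-methoxyphenoxy]-1-(3,4,5-trimethoxyphenyl)propane-1,3-diol
Product: 8 (2R,3R)-2-[2-bromo-4-(1,3-dioxolan-2-yl)-6-methoxyphenoxy]-3-hydroxy-3-(3,4,5-trimethoxyphenyl)propyl 4-methylbenzenesulfonate
Conditions: TsCl (1.1 equiv), Et3N, DMAP (cat.), CH2Cl2, 0 °C
Reagents that add atoms: p-toluenesulfonyl chloride, Cc1ccc(cc1)S(Cl)(=O)=O
Why: Selective sulfonylation of the primary hydroxyl of a primary/secondary 1,3-diol is expected on kinetic grounds, the secondary benzylic hydroxyl being hindered by the aryl and aryloxy groups.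

Step 5
Reactants: 8 (2R,3R)-2-[2-bromo-4-(1,3-dioxolan-2-yl)-6-methoxyphenoxy]-3-hydroxy-3-(3,4,5-trimethoxyphenyl)propyl 4-methylbenzenesulfonate
Product: 9 (1R,2R)-2-[2-bromo-4-(1,3-dioxolan-2-yl)-6-methoxyphenoxy]-1-(3,4,5-trimethoxyphenyl)propan-1-ol
Conditions: LiEt3BH (3 equiv), THF, 0 °C to rt
Reagents that add atoms: none
Why: SN2 displacement of the primary sulfonate by hydride (hydride reduction of a tosylate) turns the former ester carbon into the C3 methyl group; the neighbouring hydroxyl is carried as its triethylborane-complexed lithium alkoxide, and aryl bromide and acetal are inert at this temperature.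

Step 6
Reactants: 9 (1R,2R)-2-[2-bromo-4-(1,3-dioxolan-2-yl)-6-methoxyphenoxy]-1-(3,4,5-trimethoxyphenyl)propan-1-ol
Product: 11 (2R,3R)-5-methoxy-3-methyl-2-(3,4,5-trimethoxyphenyl)-2,3-dihydro-1,4-benzodioxine-7-carbaldehyde, via benzodioxane acetal 10 (not isolated)
Conditions: CuI (10 mol%), 3,4,7,8-tetramethyl-1,10-phenanthroline (20 mol%), Cs2CO3, toluene, 110 °C, argon; filter; then 1 M HCl, THF, rt
Reagents that add atoms: water, O
Why: Intramolecular Ullmann-type C–O coupling of the secondary alkoxide with the ortho bromide forms O1–C8a and closes the six-membered dioxane without breaking any bond to C2 or C3, so the threo pair becomes the trans ring with retention; the aqueous acid stage then hydrolyses the dioxolane to the aldehyde.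

Step 7
Reactants: 11 (2R,3R)-5-methoxy-3-methyl-2-(3,4,5-trimethoxyphenyl)-2,3-dihydro-1,4-benzodioxine-7-carbaldehyde
Product: 12 ethyl (E)-3-[(2R,3R)-5-methoxy-3-methyl-2-(3,4,5-trimethoxyphenyl)-2,3-dihydro-1,4-benzodioxin-7-yl]prop-2-enoate
Conditions: (EtO)2P(O)CH2CO2Et, NaH, THF, 0 °C to rt
Reagents that add atoms: triethyl phosphonoacetate, CCOC(=O)CP(=O)(OCC)OCC
Why: Horner–Wadsworth–Emmons olefination of an aromatic aldehyde with a stabilised phosphonate anion gives the E-enoate, and neither stereocentre carries an acidic hydrogen.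

Step 8
Reactants: 12 ethyl (E)-3-[(2R,3R)-5-methoxy-3-methyl-2-(3,4,5-trimethoxyphenyl)-2,3-dihydro-1,4-benzodioxin-7-yl]prop-2-enoate
Product: 13 (E)-3-[(2R,3R)-5-methoxy-3-methyl-2-(3,4,5-trimethoxyphenyl)-2,3-dihydro-1,4-benzodioxin-7-yl]prop-2-en-1-ol
Conditions: DIBAL-H (2.5 equiv), CH2Cl2, −78 °C; Rochelle salt work-up
Reagents that add atoms: none
Why: 1,2-Reduction of the α,β-unsaturated ester by DIBAL-H at low temperature gives the allylic alcohol with the E double bond intact, the aryl ethers and the dioxane ring being inert.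

**Compound list**

1 | 5-bromovanillin (3-bromo-4-hydroxy-5-methoxybenzaldehyde) | COc1cc(C=O)cc(Br)c1O | starting material
2 | 2-bromo-4-(1,3-dioxolan-2-yl)-6-methoxyphenol | COc1cc(C2OCCO2)cc(Br)c1O | intermediate
3 | ethyl diazoacetate | CCOC(=O)C=[N+]=[N-] | starting material
4 | 3,4,5-trimethoxybenzaldehyde | COc1cc(C=O)cc(OC)c1OC | starting material
5 | oxonium ylide from 2 and the carbenoid of 3, drawn metal-free (ethyl 2-{[2-bromo-4-(1,3-dioxolan-2-yl)-6-methoxyphenyl]oxonio}acetate ylide) | CCOC(=O)[CH-][OH+]c1c(Br)cc(C2OCCO2)cc1OC | intermediate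
6 | ethyl (2S,3R)-2-[2-bromo-4-(1,3-dioxolan-2-yl)-6-methoxyphenoxy]-3-hydroxy-3-(3,4,5-trimethoxyphenyl)propanoate | COc1cc([C@@H](O)[C@H](Oc2c(Br)cc(C3OCCO3)cc2OC)C(=O)OCC)cc(OC)c1OC | intermediate
7 | (1R,2R)-2-[2-bromo-4-(1,3-dioxolan-2-yl)-6-methoxyphenoxy]-1-(3,4,5-trimethoxyphenyl)propane-1,3-diol | COc1cc([C@@H](O)[C@H](Oc2c(Br)cc(C3OCCO3)cc2OC)CO)cc(OC)c1OC | intermediate
8 | (2R,3R)-2-[2-bromo-4-(1,3-dioxolan-2-yl)-6-methoxyphenoxy]-3-hydroxy-3-(3,4,5-trimethoxyphenyl)propyl 4-methylbenzenesulfonate | COc1cc([C@@H](O)[C@H](Oc2c(Br)cc(C3OCCO3)cc2OC)COS(=O)(=O)c2ccc(C)cc2)cc(OC)c1OC | intermediate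
9 | (1R,2R)-2-[2-bromo-4-(1,3-dioxolan-2-yl)-6-methoxyphenoxy]-1-(3,4,5-trimethoxyphenyl)propan-1-ol | COc1cc([C@@H](O)[C@H](Oc2c(Br)cc(C3OCCO3)cc2OC)C)cc(OC)c1OC | intermediate
10 | (2R,3R)-7-(1,3-dioxolan-2-yl)-5-methoxy-3-methyl-2-(3,4,5-trimethoxyphenyl)-2,3-dihydro-1,4-benzodioxine | COc1cc([C@H]2Oc3cc(C4OCCO4)cc(OC)c3O[C@@H]2C)cc(OC)c1OC | intermediate
11 | (2R,3R)-5-methoxy-3-methyl-2-(3,4,5-trimethoxyphenyl)-2,3-dihydro-1,4-benzodioxine-7-carbaldehyde | COc1cc([C@H]2Oc3cc(C=O)cc(OC)c3O[C@@H]2C)cc(OC)c1OC | intermediate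
12 | ethyl (E)-3-[(2R,3R)-5-methoxy-3-methyl-2-(3,4,5-trimethoxyphenyl)-2,3-dihydro-1,4-benzodioxin-7-yl]prop-2-enoate | COc1cc([C@H]2Oc3cc(/C=C/C(=O)OCC)cc(OC)c3O[C@@H]2C)cc(OC)c1OC | intermediate
13 | (E)-3-[(2R,3R)-5-methoxy-3-methyl-2-(3,4,5-trimethoxyphenyl)-2,3-dihydro-1,4-benzodioxin-7-yl]prop-2-en-1-ol | COc1cc([C@H]2Oc3cc(/C=C/CO)cc(OC)c3O[C@@H]2C)cc(OC)c1OC | target

**Step count and risks**

Total step count: 8. Longest linear sequence: 8 steps (1 to 13); 3 and 4 enter at step 2.

Steps most likely to fail: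

1. Step 2. The proton shift of the ylide may outrun addition to the weakly electrophilic aldehyde, threo or enantiofacial control may be poor, or the acid may ionise the acetal. The fallback drops the carbene assembly for chiral-pool chemistry; it sets out from phenol 2 and comes back at alcohol 9.
   - Mitsunobu etherification of 2 with methyl (S)-lactate (PPh3, DIAD, THF, 0 °C to rt) should give, with inversion, methyl (R)-2-[2-bromo-4-(1,3-dioxolan-2-yl)-6-methoxyphenoxy]propanoate F1.
   - DIBAL-H in toluene at −78 °C should stop at (R)-2-[2-bromo-4-(1,3-dioxolan-2-yl)-6-methoxyphenoxy]propanal F2, which is used at once to avoid racemisation.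
   - Addition of 3,4,5-trimethoxyphenylmagnesium bromide F3 (from 5-bromo-1,2,3-trimethoxybenzene and Mg) with MgBr2·OEt2 in CH2Cl2/THF at −78 °C is expected to follow the Cram-chelate mode, the aryloxy/methoxy pair assisting chelation. This should give mainly the threo alcohol 9; the minor erythro isomer is removed by chromatography.

2. Step 6. The hindered, electron-rich aryl bromide may couple only slowly with the secondary benzylic alkoxide, with loss of bromine or oxidation of the carbinol competing. The fallback reverses the polarity of the closure: O1 is first placed on ring A and then closes onto C2. It sets out from 9 and comes back at aldehyde 11.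
   - Miyaura borylation (Pd(dppf)Cl2, B2pin2, KOAc, dioxane, 90 °C) should give (1R,2R)-2-[4-(1,3-dioxolan-2-yl)-2-methoxy-6-(4,4,5,5-tetramethyl-1,3,2-dioxaborolan-2-yl)phenoxy]-1-(3,4,5-trimethoxyphenyl)propan-1-ol F4.
   - Oxidation (H2O2, NaOH, THF, 0 °C) should give the phenol (1R,2R)-2-[4-(1,3-dioxolan-2-yl)-2-hydroxy-6-methoxyphenoxy]-1-(3,4,5-trimethoxyphenyl)propan-1-ol F5.
   - TsOH·H2O in wet toluene/THF ionises the benzylic alcohol of F5 to the trimethoxybenzyl cation, which the new phenol captures (acid-mediated SN1 etherification). With C3 untouched, closure under thermodynamic control should favour the diequatorial trans ring, and the acetal is hydrolysed in the same pot to give 11.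

3. Step 5. The neighbouring alkoxide may displace the tosylate itself (four-membered ether formation), or hydride may attack the aryl bromide. The fallback changes the order: ring closure first, deoxygenation afterwards, when neither a free hydroxyl nor a bromide remains. It sets out from diol 7 and comes back at the benzodioxane acetal 10, which is then hydrolysed by the acid stage of step 6.
   - Selective silylation of the primary hydroxyl (TBSCl, imidazole, CH2Cl2, 0 °C) should give (1R,2R)-2-[2-bromo-4-(1,3-dioxolan-2-yl)-6-methoxyphenoxy]-3-[(tert-butyldimethylsilyl)oxy]-1-(3,4,5-trimethoxyphenyl)propan-1-ol F6.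
   - The CuI-catalysed closure of step 6, without the acid stage, should give tert-butyl{[(2R,3R)-7-(1,3-dioxolan-2-yl)-5-methoxy-2-(3,4,5-trimethoxyphenyl)-2,3-dihydro-1,4-benzodioxin-3-yl]methoxy}dimethylsilane F7.
   - TBAF in THF frees [(2R,3R)-7-(1,3-dioxolan-2-yl)-5-methoxy-2-(3,4,5-trimethoxyphenyl)-2,3-dihydro-1,4-benzodioxin-3-yl]methanol F8.
   - TsCl, Et3N and DMAP convert F8 into [(2R,3R)-7-(1,3-dioxolan-2-yl)-5-methoxy-2-(3,4,5-trimethoxyphenyl)-2,3-dihydro-1,4-benzodioxin-3-yl]methyl 4-methylbenzenesulfonate F9, which LiEt3BH in THF reduces to 10.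

**Further compounds**

F1 | step 2 | methyl (R)-2-[2-bromo-4-(1,3-dioxolan-2-yl)-6-methoxyphenoxy]propanoate | COC(=O)[C@@H](C)Oc1c(Br)cc(C2OCCO2)cc1OC
F2 | step 2 | (R)-2-[2-bromo-4-(1,3-dioxolan-2-yl)-6-methoxyphenoxy]propanal | O=C[C@@H](C)Oc1c(Br)cc(C2OCCO2)cc1OC
F3 | step 2 | 3,4,5-trimethoxyphenylmagnesium bromide | COc1cc([Mg]Br)cc(OC)c1OC
F4 | step 6 | (1R,2R)-2-[4-(1,3-dioxolan-2-yl)-2-methoxy-6-(4,4,5,5-tetramethyl-1,3,2-dioxaborolan-2-yl)phenoxy]-1-(3,4,5-trimethoxyphenyl)propan-1-ol | COc1cc([C@@H](O)[C@H](Oc2c(B3OC(C)(C)C(C)(C)O3)cc(C3OCCO3)cc2OC)C)cc(OC)c1OC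
F5 | step 6 | (1R,2R)-2-[4-(1,3-dioxolan-2-yl)-2-hydroxy-6-methoxyphenoxy]-1-(3,4,5-trimethoxyphenyl)propan-1-ol | COc1cc([C@@H](O)[C@H](Oc2c(O)cc(C3OCCO3)cc2OC)C)cc(OC)c1OC
F6 | step 5 | (1R,2R)-2-[2-bromo-4-(1,3-dioxolan-2-yl)-6-methoxyphenoxy]-3-[(tert-butyldimethylsilyl)oxy]-1-(3,4,5-trimethoxyphenyl)propan-1-ol | COc1cc([C@@H](O)[C@H](Oc2c(Br)cc(C3OCCO3)cc2OC)CO[Si](C)(C)C(C)(C)C)cc(OC)c1OC
F7 | step 5 | tert-butyl{[(2R,3R)-7-(1,3-dioxolan-2-yl)-5-methoxy-2-(3,4,5-trimethoxyphenyl)-2,3-dihydro-1,4-benzodioxin-3-yl]methoxy}dimethylsilane | COc1cc([C@H]2Oc3cc(C4OCCO4)cc(OC)c3O[C@@H]2CO[Si](C)(C)C(C)(C)C)cc(OC)c1OC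
F8 | step 5 | [(2R,3R)-7-(1,3-dioxolan-2-yl)-5-methoxy-2-(3,4,5-trimethoxyphenyl)-2,3-dihydro-1,4-benzodioxin-3-yl]methanol | COc1cc([C@H]2Oc3cc(C4OCCO4)cc(OC)c3O[C@@H]2CO)cc(OC)c1OC
F9 | step 5 | [(2R,3R)-7-(1,3-dioxolan-2-yl)-5-methoxy-2-(3,4,5-trimethoxyphenyl)-2,3-dihydro-1,4-benzodioxin-3-yl]methyl 4-methylbenzenesulfonate | COc1cc([C@H]2Oc3cc(C4OCCO4)cc(OC)c3O[C@@H]2COS(=O)(=O)c2ccc(C)cc2)cc(OC)c1OC
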